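## Retrosynthetic overview

1. The target is opened from an enol δ-lactone, a temporary ring that ties the side-chain acid to the oxygen of the future dienone ketone. That lactone comes from a ligand-controlled dearomative C-prenylation of a hexasubstituted phloroglucinol-type arene, which creates the quaternary carbon.
2. The cis-2,3-dimethyl-dihydropyranone ring is closed by a Mitsunobu reaction (inversion) on an anti-aldol chain. The arene comes from the benzannulation of cyclobutenone 14 with siloxyalkyne 21. This step makes the bond from the future dienone carbonyl carbon to the future quaternary carbon, and the bond from the pyran-oxygen-bearing carbon to the carbon that carries the pyranone carbonyl. It sacrifices the cyclobutenone bond between the carbonyl carbon and its substituted alkene carbon, a temporary bond.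
3. Enabling feature: the carbocycle is a dearomatised phloroglucinol. Ketone O, pyran O and enol O sit on alternate ring carbons, and the quaternary carbon lies between the ketone carbon and the pyran-O carbon. A vinylketene carbonyl carbon and the oxygenated carbon of an ynol ether end up 1,3 on a new ring with the alkyl-bearing alkyne carbon between them, which is exactly this pattern.
4. Fragments: the acid side chain from 3-propylglutaric anhydride (desymmetrisation), the aldol unit from methyl (S)-3-hydroxybutanoate, the monoterpene unit from (R)-limonene oxide. The cyclobutenone is made by a ketene–ynol ether [2+2].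
5. Ring order: cyclobutenone (temporary) → benzene ring (key step) → δ-lactone (temporary) → dihydropyranone → dearomatisation and lactone opening.

Key step: step 13

Remark: the sense of induction of catalyst-controlled step 1 is assumed as written; if it proves opposite, the pseudo-enantiomeric alkaloid catalyst is used instead. In step 18, whichever antipode of the ligand gives 33 is meant.

## Route

Step 1
Reactants: 1 3-propylglutaric anhydride
Product: 2 (3R)-3-(2-methoxy-2-oxoethyl)hexanoic acid
Conditions: MeOH (10 equiv), (DHQ)2AQN (10 mol %), Et2O, −30 °C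
Reagents that add atoms: methanol, CO
Why: Cinchona-alkaloid-catalysed desymmetrising alcoholysis of a 3-substituted glutaric anhydride; the chiral amine selects one enantiotopic carbonyl and so sets the propyl-bearing stereocentre.

Step 2
Reactants: 2 (3R)-3-(2-methoxy-2-oxoethyl)hexanoic acid
Product: 3 methyl (3S)-3-(2-chloro-2-oxoethyl)hexanoate
Conditions: (COCl)2, DMF (cat.), CH2Cl2, 0 °C → rt
Reagents that add atoms: oxalyl chloride, O=C(Cl)C(=O)Cl
Why: Standard acid chloride formation; the stereocentre is untouched (only the CIP label changes).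

Step 3
Reactants: 4 methyl (3S)-3-hydroxybutanoate
Product: 6 methyl (2S,3S)-3-hydroxy-2-methylbutanoate, via dianion 5 (not isolated)
Conditions: LiN(i-Pr)2 (2.2 equiv), THF, −78 → −20 °C; MeI, −78 → 0 °C
Reagents that add atoms: iodomethane, CI
Why: Fráter–Seebach alkylation; the chelated dilithium alkoxide-enolate should be methylated anti to the carbinol substituent, giving the anti (2S,3S) ester.

Step 4
Reactants: 6 methyl (2S,3S)-3-hydroxy-2-methylbutanoate
Product: 7 methyl (2S,3S)-3-[(tert-butyldimethylsilyl)oxy]-2-methylbutanoate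
Conditions: t-BuMe2SiCl, imidazole, DMF, rt
Reagents that add atoms: tert-butyldimethylsilyl chloride, C[Si](C)(Cl)C(C)(C)C
Why: Routine silylation of a secondary alcohol.

Step 5
Reactants: 7 methyl (2S,3S)-3-[(tert-butyldimethylsilyl)oxy]-2-methylbutanoate
Product: 8 (2S,3S)-3-[(tert-butyldimethylsilyl)oxy]-2-methylbutanal
Conditions: (i-Bu)2AlH (1.05 equiv), CH2Cl2, −78 °C; Rochelle salt work-up
Reagents that add atoms: none
Why: Partial reduction of a β-silyloxy ester stops at the aldehyde at −78 °C; the aldehyde is used crude to avoid α-epimerisation.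

Step 6
Reactants: 8 (2S,3S)-3-[(tert-butyldimethylsilyl)oxy]-2-methylbutanal, 9 ethoxyacetylene
Product: 11 (3RS,4R,5S)-5-[(tert-butyldimethylsilyl)oxy]-1-ethoxy-4-methylhex-1-yn-3-ol, via lithium ethoxyacetylide 10 (not isolated)
Conditions: 9, n-BuLi, THF, −78 °C; then 8, −78 °C; aq. NH4Cl
Reagents that add atoms: none
Why: 1,2-Addition of a lithium acetylide to an aldehyde; the new carbinol is formed as an epimer mixture on purpose, because it is oxidised to the ketone in step 15.

Step 7
Reactants: 11 (3RS,4R,5S)-5-[(tert-butyldimethylsilyl)oxy]-1-ethoxy-4-methylhex-1-yn-3-ol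
Product: 12 (3RS,4S,5S)-3,5-bis[(tert-butyldimethylsilyl)oxy]-1-ethoxy-4-methylhex-1-yne
Conditions: t-BuMe2SiCl, imidazole, DMAP (cat.), DMF, rt
Reagents that add atoms: tert-butyldimethylsilyl chloride, C[Si](C)(Cl)C(C)(C)C
Why: Buffered silylation protects the propargylic alcohol from ketene acylation and leaves the acid-sensitive ynol ether intact.

Step 8
Reactants: 3 methyl (3S)-3-(2-chloro-2-oxoethyl)hexanoate, 12 (3RS,4S,5S)-3,5-bis[(tert-butyldimethylsilyl)oxy]-1-ethoxy-4-methylhex-1-yne
Product: 14 methyl (3S)-3-{3-[(1RS,2S,3S)-1,3-bis(tert-butyldimethylsilyloxy)-2-methylbutyl]-2-ethoxy-4-oxocyclobut-2-en-1-yl}hexanoate, via ketene 13 (not isolated)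
Conditions: Et3N (1.5 equiv), slow addition of 3 (1.5 equiv) to 12, CH2Cl2, rt → 40 °C
Reagents that add atoms: none
Why: Ketene–alkoxyalkyne [2+2] cycloaddition; the nucleophilic alkyl-bearing alkyne carbon attacks the ketene carbonyl carbon, giving the 3-ethoxycyclobutenone regiospecifically, and the ring sp3 carbon forms as an irrelevant epimer mixture.

Step 9
Reactants: 15 (4R)-limonene 1,2-oxide
Product: 16 (3R)-6-oxo-3-(prop-1-en-2-yl)heptanal
Conditions: H5IO6, THF/H2O, 0 °C → rt
Reagents that add atoms: water, O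
Why: Periodic acid hydrolyses the epoxide and cleaves the resulting glycol in one pot; the isopropenyl-bearing stereocentre of limonene is carried over unchanged.

Step 10
Reactants: 16 (3R)-6-oxo-3-(prop-1-en-2-yl)heptanal
Product: 17 (5R)-8,8-dibromo-5-(prop-1-en-2-yl)oct-7-en-2-one
Conditions: CBr4, PPh3, CH2Cl2, 0 °C
Reagents that add atoms: carbon tetrabromide, BrC(Br)(Br)Br
Why: First stage of the Corey–Fuchs reaction; the dibromomethylene ylide should react with the aldehyde far faster than with the methyl ketone.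

Step 11
Reactants: 17 (5R)-8,8-dibromo-5-(prop-1-en-2-yl)oct-7-en-2-one
Product: 18 (4R)-1,1-dibromo-7-methyl-4-(prop-1-en-2-yl)octa-1,7-diene
Conditions: Ph3PCH3Br, NaN(SiMe3)2, THF, 0 °C → rt
Reagents that add atoms: methyltriphenylphosphonium bromide, C[P+](c1ccccc1)(c1ccccc1)c1ccccc1.[Br-]
Why: Wittig methylenation of the ketone; the dibromoalkene is inert to the non-stabilised ylide.

Step 12
Reactants: 18 (4R)-1,1-dibromo-7-methyl-4-(prop-1-en-2-yl)octa-1,7-diene
Product: 21 triisopropyl{[(4R)-7-methyl-4-(prop-1-en-2-yl)oct-7-en-1-yn-1-yl]oxy}silane, via lithium acetylide 19 (not isolated), via lithium ynolate 20 (not isolated)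
Conditions: n-BuLi (2.1 equiv), THF, −78 °C; LiOOt-Bu (from t-BuOOH and LiN(SiMe3)2), −78 → 0 °C; i-Pr3SiOTf, −78 °C
Reagents that add atoms: tert-butyl hydroperoxide, CC(C)(C)OO; triisopropylsilyl trifluoromethanesulfonate, CC(C)[Si](C(C)C)(C(C)C)OS(=O)(=O)C(F)(F)F
Why: Second stage of the Corey–Fuchs reaction gives the lithium acetylide, electrophilic oxygen transfer from the lithium peroxide converts it to the ynolate, and the bulky silyl triflate traps the ynolate on oxygen.

Step 13
Reactants: 14 methyl (3S)-3-{3-[(1RS,2S,3S)-1,3-bis(tert-butyldimethylsilyloxy)-2-methylbutyl]-2-ethoxy-4-oxocyclobut-2-en-1-yl}hexanoate, 21 triisopropyl{[(4R)-7-methyl-4-(prop-1-en-2-yl)oct-7-en-1-yn-1-yl]oxy}silane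
Product: 26 methyl (3S)-3-{3-[(1RS,2S,3S)-1,3-bis(tert-butyldimethylsilyloxy)-2-methylbutyl]-2-ethoxy-6-hydroxy-5-[(2R)-5-methyl-2-(prop-1-en-2-yl)hex-5-en-1-yl]-4-(triisopropylsilyloxy)phenyl}hexanoate, via vinylketene 22 (not isolated), via vinylcyclobutenone 23 (not isolated), via dienylketene 24 (not isolated), via cyclohexadienone 25 (not isolated)
Conditions: 21 (1.3 equiv), toluene, 80 °C then 145 °C (sealed tube)
Reagents that add atoms: none
Why: On heating, 14 should undergo 4π-electrocyclic ring opening to vinylketene 22, whose carbonyl carbon is attacked by the nucleophilic, alkyl-bearing carbon of siloxyalkyne 21 in a regiospecific [2+2] cycloaddition that makes both new bonds at once (23); 23 then ring-opens, cleaving the temporary bond inherited from 14, to dienylketene 24, which closes by 6π-electrocyclisation to dienone 25 and tautomerises to phenol 26. The closest known reaction type is the thermal benzannulation of cyclobutenones with siloxyalkynes (Danheiser benzannulation), used here with a 3-alkoxycyclobutenone so that a phloroglucinol pattern results. The four-membered ring of 23 closes by ketene–alkyne [2+2] and the six-membered ring by thermal 6π-electrocyclic closure of the (Z)-dienylketene, with the reversible opening of 23 feeding the reactive geometry. No stereocentre is created: the sp3 ring carbon of 14 becomes aromatic, so both of its epimers converge on one product, and the silyloxy-carbon epimers are levelled in step 15. The step needs regioselectivity in the [2+2] event and chemoselectivity for the ynol ether over the three isolated alkenes; both follow from the polarisation of the siloxyalkyne, which places the silyloxy carbon next to the carbon bearing the aldol chain and the monoterpene chain between the two oxygens.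

Step 14
Reactants: 26 methyl (3S)-3-{3-[(1RS,2S,3S)-1,3-bis(tert-butyldimethylsilyloxy)-2-methylbutyl]-2-ethoxy-6-hydroxy-5-[(2R)-5-methyl-2-(prop-1-en-2-yl)hex-5-en-1-yl]-4-(triisopropylsilyloxy)phenyl}hexanoate
Product: 28 (4S)-6-[(1RS,2S,3S)-1,3-dihydroxy-2-methylbutyl]-5-ethoxy-7-hydroxy-8-[(2R)-5-methyl-2-(prop-1-en-2-yl)hex-5-en-1-yl]-4-propylchroman-2-one, via desilylated hydroxy ester 27 (not isolated)
Conditions: Bu4NF (5 equiv), THF, 0 °C → rt; aq. NH4Cl
Reagents that add atoms: none
Why: Fluoride cleaves the aryl and alkyl silyl ethers, and the phenoxide next to the side chain (the other ortho oxygen is the ethyl ether) should close the buttressed δ-lactone on the methyl ester; any 26 that has already lactonised thermally converges here.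

Step 15
Reactants: 28 (4S)-6-[(1RS,2S,3S)-1,3-dihydroxy-2-methylbutyl]-5-ethoxy-7-hydroxy-8-[(2R)-5-methyl-2-(prop-1-en-2-yl)hex-5-en-1-yl]-4-propylchroman-2-one
Product: 29 (4S)-5-ethoxy-7-hydroxy-6-[(2S,3S)-3-hydroxy-2-methylbutanoyl]-8-[(2R)-5-methyl-2-(prop-1-en-2-yl)hex-5-en-1-yl]-4-propylchroman-2-one
Conditions: MnO2 (excess), CH2Cl2, rt
Reagents that add atoms: none
Why: MnO2 oxidises the benzylic alcohol chemoselectively over the aliphatic secondary alcohol, and both carbinol epimers give the same aryl ketone.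

Step 16
Reactants: 29 (4S)-5-ethoxy-7-hydroxy-6-[(2S,3S)-3-hydroxy-2-methylbutanoyl]-8-[(2R)-5-methyl-2-(prop-1-en-2-yl)hex-5-en-1-yl]-4-propylchroman-2-one
Product: 30 tricyclic lactone chromanone: (4S)-5-ethoxy-4-propyl-8-[(2R)-5-methyl-2-(prop-1-en-2-yl)hex-5-en-1-yl]chroman-2-one carrying a fused cis-(2R,3S)-2,3-dimethyl-2,3-dihydropyran-4-one ring (carbonyl on C6, ring oxygen on C7)
Conditions: PPh3, DIAD, toluene, 0 °C → rt
Reagents that add atoms: none
Why: Mitsunobu etherification; the only free phenol displaces the activated secondary carbinol intramolecularly with inversion (S → R), which turns the anti-aldol unit into the cis-2,3-dimethyl ring.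

Step 17
Reactants: 30 tricyclic lactone chromanone (5-ethoxy)
Product: 31 tricyclic lactone chromanone with free 5-OH: as 30 with the ethoxy group replaced by a hydroxyl chelated to the pyranone carbonyl
Conditions: BCl3 (3 equiv), CH2Cl2, −78 → −20 °C; aq. NaHCO3
Reagents that add atoms: none
Why: Chelation of boron between the pyranone carbonyl and the peri ethoxy oxygen directs dealkylation to that ether only; the ring ether and the lactone cannot chelate, and the 1,1-disubstituted alkenes should tolerate BCl3 at low temperature.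

Step 18
Reactants: 31 tricyclic lactone chromanone with free 5-OH, 32 tert-butyl 2-methylbut-3-en-2-yl carbonate
Product: 33 enol δ-lactone dienone: dearomatised tricycle in which the former C8 (para to the former 5-OH) is quaternary (R) and carries the prenyl and the (2R)-5-methyl-2-(prop-1-en-2-yl)hex-5-en-1-yl groups, with C5 now a ketone
Conditions: Pd2(dba)3 (2.5 mol %), DACH-phenyl Trost ligand (7.5 mol %, enantiomer chosen for the configuration of the quaternary carbon), 32 (1.5 equiv), THF, 0 °C → rt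
Reagents that add atoms: none
Why: Asymmetric Tsuji–Trost allylic dearomatisation; the phenoxide attacks the π-prenyl complex of palladium at its unsubstituted terminus through its para carbon, the only activated ring carbon that is not a ring-fusion atom, O-prenylation being reversible under zerovalent palladium, and the chiral ligand selects the face and sets the quaternary centre.

Step 19
Reactants: 33 enol δ-lactone dienone
Product: 34 CNP0294320.1 (target)
Conditions: LiOH (3 equiv), THF/H2O, 0 °C; 1 M HCl to pH 3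
Reagents that add atoms: water, O
Why: The enol lactone is a vinylogous anhydride and should open at the acyl carbon under very mild conditions; the triketone enolate formed resists further enolisation, which protects the cis-chromanone, and acidification gives the target tautomer.

## Compound list

1 | 3-propylglutaric anhydride (4-propyloxane-2,6-dione) | CCCC1CC(=O)OC(=O)C1 | starting material
2 | (3R)-3-(2-methoxy-2-oxoethyl)hexanoic acid | OC(=O)C[C@@H](CCC)CC(=O)OC | intermediate
3 | methyl (3S)-3-(2-chloro-2-oxoethyl)hexanoate | ClC(=O)C[C@@H](CCC)CC(=O)OC | intermediate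
4 | methyl (3S)-3-hydroxybutanoate | O[C@@H](C)CC(=O)OC | starting material
5 | dilithium alkoxide-enolate of 4 (dianion) | [Li]O[C@@H](C)C=C(O[Li])OC | intermediate
6 | methyl (2S,3S)-3-hydroxy-2-methylbutanoate | O[C@@H](C)[C@H](C)C(=O)OC | intermediate
7 | methyl (2S,3S)-3-[(tert-butyldimethylsilyl)oxy]-2-methylbutanoate | CC(C)(C)[Si](C)(C)O[C@@H](C)[C@H](C)C(=O)OC | intermediate
8 | (2S,3S)-3-[(tert-butyldimethylsilyl)oxy]-2-methylbutanal | CC(C)(C)[Si](C)(C)O[C@@H](C)[C@H](C)C=O | intermediate
9 | ethoxyacetylene | C#COCC | starting material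
10 | lithium ethoxyacetylide | [Li]C#COCC | intermediate
11 | (3RS,4R,5S)-5-[(tert-butyldimethylsilyl)oxy]-1-ethoxy-4-methylhex-1-yn-3-ol | CCOC#CC(O)[C@@H](C)[C@H](C)O[Si](C)(C)C(C)(C)C | intermediate
12 | (3RS,4S,5S)-3,5-bis[(tert-butyldimethylsilyl)oxy]-1-ethoxy-4-methylhex-1-yne | CCOC#CC(O[Si](C)(C)C(C)(C)C)[C@@H](C)[C@H](C)O[Si](C)(C)C(C)(C)C | intermediate
13 | methyl (3S)-3-(2-oxoethenyl)hexanoate (ketene) | O=C=C[C@@H](CCC)CC(=O)OC | intermediate
14 | methyl (3S)-3-{3-[(1RS,2S,3S)-1,3-bis(tert-butyldimethylsilyloxy)-2-methylbutyl]-2-ethoxy-4-oxocyclobut-2-en-1-yl}hexanoate (epimers at the ring sp3 carbon) | O=C1C(C(O[Si](C)(C)C(C)(C)C)[C@@H](C)[C@H](C)O[Si](C)(C)C(C)(C)C)=C(OCC)C1[C@@H](CCC)CC(=O)OC | intermediate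
15 | (4R)-limonene 1,2-oxide (cis/trans mixture) | CC12OC1C[C@@H](CC2)C(=C)C | starting material
16 | (3R)-6-oxo-3-(prop-1-en-2-yl)heptanal | CC(=O)CC[C@H](CC=O)C(=C)C | intermediate
17 | (5R)-8,8-dibromo-5-(prop-1-en-2-yl)oct-7-en-2-one | CC(=O)CC[C@H](CC=C(Br)Br)C(=C)C | intermediate
18 | (4R)-1,1-dibromo-7-methyl-4-(prop-1-en-2-yl)octa-1,7-diene | C=C(C)CC[C@H](CC=C(Br)Br)C(=C)C | intermediate
19 | lithium (4R)-7-methyl-4-(prop-1-en-2-yl)oct-7-en-1-yn-1-ide | C=C(C)CC[C@H](CC#C[Li])C(=C)C | intermediate
20 | lithium (4R)-7-methyl-4-(prop-1-en-2-yl)oct-7-en-1-yn-1-olate | C=C(C)CC[C@H](CC#CO[Li])C(=C)C | intermediate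
21 | triisopropyl{[(4R)-7-methyl-4-(prop-1-en-2-yl)oct-7-en-1-yn-1-yl]oxy}silane | C=C(C)CC[C@H](CC#CO[Si](C(C)C)(C(C)C)C(C)C)C(=C)C | intermediate
22 | vinylketene from ring opening of 14 | O=C=C(C(O[Si](C)(C)C(C)(C)C)[C@@H](C)[C@H](C)O[Si](C)(C)C(C)(C)C)C(OCC)=C[C@@H](CCC)CC(=O)OC | intermediate
23 | 4-vinylcyclobutenone from [2+2] of 22 and 21 | O=C1C(C[C@@H](CCC(C)=C)C(=C)C)=C(O[Si](C(C)C)(C(C)C)C(C)C)C1(C(O[Si](C)(C)C(C)(C)C)[C@@H](C)[C@H](C)O[Si](C)(C)C(C)(C)C)C(OCC)=C[C@@H](CCC)CC(=O)OC | intermediate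
24 | dienylketene from ring opening of 23 | O=C=C(C[C@@H](CCC(C)=C)C(=C)C)C(O[Si](C(C)C)(C(C)C)C(C)C)=C(C(O[Si](C)(C)C(C)(C)C)[C@@H](C)[C@H](C)O[Si](C)(C)C(C)(C)C)C(OCC)=C[C@@H](CCC)CC(=O)OC | intermediate
25 | cyclohexa-2,4-dienone tautomer of 26 | O=C1C(C[C@@H](CCC(C)=C)C(=C)C)=C(O[Si](C(C)C)(C(C)C)C(C)C)C(C(O[Si](C)(C)C(C)(C)C)[C@@H](C)[C@H](C)O[Si](C)(C)C(C)(C)C)=C(OCC)C1[C@@H](CCC)CC(=O)OC | intermediate
26 | methyl (3S)-3-{3-[(1RS,2S,3S)-1,3-bis(tert-butyldimethylsilyloxy)-2-methylbutyl]-2-ethoxy-6-hydroxy-5-[(2R)-5-methyl-2-(prop-1-en-2-yl)hex-5-en-1-yl]-4-(triisopropylsilyloxy)phenyl}hexanoate | Oc1c(C[C@@H](CCC(C)=C)C(=C)C)c(O[Si](C(C)C)(C(C)C)C(C)C)c(C(O[Si](C)(C)C(C)(C)C)[C@@H](C)[C@H](C)O[Si](C)(C)C(C)(C)C)c(OCC)c1[C@@H](CCC)CC(=O)OC | intermediate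
27 | desilylated hydroxy ester (methyl ester, three free OH on the chain and ring) | Oc1c(C[C@@H](CCC(C)=C)C(=C)C)c(O)c(C(O)[C@@H](C)[C@H](C)O)c(OCC)c1[C@@H](CCC)CC(=O)OC | intermediate
28 | (4S)-6-[(1RS,2S,3S)-1,3-dihydroxy-2-methylbutyl]-5-ethoxy-7-hydroxy-8-[(2R)-5-methyl-2-(prop-1-en-2-yl)hex-5-en-1-yl]-4-propylchroman-2-one | O=C1C[C@H](CCC)c2c(OCC)c(C(O)[C@@H](C)[C@H](C)O)c(O)c(C[C@@H](CCC(C)=C)C(=C)C)c2O1 | intermediate
29 | (4S)-5-ethoxy-7-hydroxy-6-[(2S,3S)-3-hydroxy-2-methylbutanoyl]-8-[(2R)-5-methyl-2-(prop-1-en-2-yl)hex-5-en-1-yl]-4-propylchroman-2-one | O=C1C[C@H](CCC)c2c(OCC)c(C(=O)[C@@H](C)[C@H](C)O)c(O)c(C[C@@H](CCC(C)=C)C(=C)C)c2O1 | intermediate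
30 | tricyclic lactone chromanone, 5-ethoxy (cis-(2R,3S)-dimethylpyranone fused at C6/C7 of the (4S)-4-propylchroman-2-one) | O=C1C[C@H](CCC)c2c(OCC)c3C(=O)[C@@H](C)[C@@H](C)Oc3c(C[C@@H](CCC(C)=C)C(=C)C)c2O1 | intermediate
31 | tricyclic lactone chromanone, 5-hydroxy | O=C1C[C@H](CCC)c2c(O)c3C(=O)[C@@H](C)[C@@H](C)Oc3c(C[C@@H](CCC(C)=C)C(=C)C)c2O1 | intermediate
32 | tert-butyl 2-methylbut-3-en-2-yl carbonate | CC(C)(C=C)OC(=O)OC(C)(C)C | starting material
33 | enol δ-lactone dienone (C-prenylated, quaternary carbon R) | C=C(C)CC[C@H](C[C@@]1(CC=C(C)C)C2=C([C@@H](CCC)CC(=O)O2)C(=O)C3=C1O[C@H](C)[C@H](C)C3=O)C(=C)C | intermediate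
34 | CNP0294320.1 | C=C(C)CC[C@H](C[C@@]1(CC=C(C)C)C(=O)C([C@@H](CCC)CC(=O)O)=C(O)C2=C1O[C@H](C)[C@H](C)C2=O)C(=C)C | target

## Step count and risks

Total step count: 19. Longest linear sequence: 13 steps (steps 3–8, then 13–19).

Steps most likely to fail:

**Step 18.** Attack of the phenoxide on the π-prenyl complex may show poor facial selectivity at the new quaternary carbon, or may stall at the O-prenyl ether. The fallback sets out from 31 and returns at 33. It replaces the palladium π-allyl pathway by ion-pair control: prenyl bromide, solid Cs2CO3 and a cinchona-derived N-(9-anthracenylmethyl)ammonium phase-transfer catalyst in toluene at −20 °C, so that the chiral cation shields one face of the phenoxide in a direct SN2 C-alkylation. This fallback makes no new compound. The two epimers at the quaternary carbon are diastereomers and can be separated if selectivity stays moderate.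

**Step 13.** The intermolecular [2+2] between the fully substituted vinylketene and the siloxyalkyne may be outrun by ketene dimerisation, or the cascade may stall before the 6π closure, because of the bulky bis-silyloxybutyl group. The fallback sets out from 3 and 9 and returns at 28.
- The ketene from 3 (Et3N) is combined with parent 9 to give the unhindered methyl (3S)-3-[(1RS)-2-ethoxy-4-oxocyclobut-2-en-1-yl]hexanoate F1.
- Benzannulation of F1 with 21 under the conditions of step 13 should give methyl (3S)-3-{2-ethoxy-6-hydroxy-5-[(2R)-5-methyl-2-(prop-1-en-2-yl)hex-5-en-1-yl]-4-(triisopropylsilyloxy)phenyl}hexanoate F2, with one free ring position.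
- Bu4NF desilylates and lactonises F2 to (4S)-5-ethoxy-7-hydroxy-8-[(2R)-5-methyl-2-(prop-1-en-2-yl)hex-5-en-1-yl]-4-propylchroman-2-one F3.
- The bromomagnesium phenoxide of F3 (EtMgBr, 1 equiv, toluene) undergoes ortho-specific hydroxyalkylation with aldehyde 8 to give (4S)-6-[(1RS,2R,3S)-3-(tert-butyldimethylsilyloxy)-1-hydroxy-2-methylbutyl]-5-ethoxy-7-hydroxy-8-[(2R)-5-methyl-2-(prop-1-en-2-yl)hex-5-en-1-yl]-4-propylchroman-2-one F4.
- Bu4NF then converts F4 into 28.

**Step 16.** Activation of the β-hydroxy ketone may lead to E1cB elimination or retro-aldol cleavage instead of SN2 closure, with loss of the cis configuration. The fallback sets out from 29 and returns at 30. The alcohol is dehydrated on purpose with the Burgess reagent (benzene, 50 °C) to (4S)-5-ethoxy-7-hydroxy-6-[(E)-2-methylbut-2-enoyl]-8-[(2R)-5-methyl-2-(prop-1-en-2-yl)hex-5-en-1-yl]-4-propylchroman-2-one F5. F5 is then cyclised by a (−)-quinine-catalysed, cis-selective enantioselective intramolecular oxa-Michael addition in chlorobenzene at rt to give 30.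

## Further compounds

F0 | step 18 | none | none
F1 | step 13 | methyl (3S)-3-[(1RS)-2-ethoxy-4-oxocyclobut-2-en-1-yl]hexanoate | O=C1C=C(OCC)C1[C@@H](CCC)CC(=O)OC
F2 | step 13 | methyl (3S)-3-{2-ethoxy-6-hydroxy-5-[(2R)-5-methyl-2-(prop-1-en-2-yl)hex-5-en-1-yl]-4-(triisopropylsilyloxy)phenyl}hexanoate | Oc1c(C[C@@H](CCC(C)=C)C(=C)C)c(O[Si](C(C)C)(C(C)C)C(C)C)cc(OCC)c1[C@@H](CCC)CC(=O)OC
F3 | step 13 | (4S)-5-ethoxy-7-hydroxy-8-[(2R)-5-methyl-2-(prop-1-en-2-yl)hex-5-en-1-yl]-4-propylchroman-2-one | O=C1C[C@H](CCC)c2c(OCC)cc(O)c(C[C@@H](CCC(C)=C)C(=C)C)c2O1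
F4 | step 13 | (4S)-6-[(1RS,2R,3S)-3-(tert-butyldimethylsilyloxy)-1-hydroxy-2-methylbutyl]-5-ethoxy-7-hydroxy-8-[(2R)-5-methyl-2-(prop-1-en-2-yl)hex-5-en-1-yl]-4-propylchroman-2-one | O=C1C[C@H](CCC)c2c(OCC)c(C(O)[C@@H](C)[C@H](C)O[Si](C)(C)C(C)(C)C)c(O)c(C[C@@H](CCC(C)=C)C(=C)C)c2O1
F5 | step 16 | (4S)-5-ethoxy-7-hydroxy-6-[(E)-2-methylbut-2-enoyl]-8-[(2R)-5-methyl-2-(prop-1-en-2-yl)hex-5-en-1-yl]-4-propylchroman-2-one | O=C1C[C@H](CCC)c2c(OCC)c(C(=O)/C(C)=C/C)c(O)c(C[C@@H](CCC(C)=C)C(=C)C)c2O1
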